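**Retrosynthetic overview**
- Oxirane last: chiral-dioxirane (Shi) epoxidation of the (Z)-trisubstituted allyl aryl ether.
- Aryl ether: SN2 of umbelliferone on a (Z)-allylic bromide.
- Bromide and γ-lactone both come from one 2-substituted 4-methyl-3,6-dihydro-2H-pyran: Me2BBr cuts the allylic C–O bond, and the freed secondary hydroxyl closes the lactone.
- Dihydropyran: IDPi-catalysed hetero-Diels–Alder of isoprene with a β-silyloxy aldehyde (sets lactone C-5; the ring fixes the Z olefin).
- Aldehyde: new IDPi/silylium Mukaiyama aldol of the acetaldehyde enol silane with ethyl pyruvate (first stereocentre). Ring order: dihydropyran (temporary), then γ-lactone, then oxirane; the coumarin is bought.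

Assumption: both antipodes of the chiral acid catalysts and of the Shi ketone are available, the antipode giving the stated face is used, and catalysts are not counted as starting materials or steps.

**Step 1**
Reactants: 1 ethyl pyruvate; 2 trimethyl(vinyloxy)silane
Product: 3 ethyl (2R)-2-methyl-4-oxo-2-(trimethylsilyloxy)butanoate
Conditions: confined chiral imidodiphosphorimidate acid (IDPi, 1 mol %), 2 (1.5 equiv), toluene, −60 °C
Reagents that add atoms: none
Why: Proposed new method: the IDPi acid is silylated by 2 to a silylium-type Lewis acid that activates the ketone oxygen of 1 inside the chiral anion pocket, 2 adds to the Re face (methyl versus ester discrimination) and the silyl group ends on the new tertiary oxygen, while the bulky β,β-disubstituted product aldehyde is excluded from a second aldol; the closest known reactions are the IDPi-catalysed Mukaiyama aldol of acetaldehyde silyl enol ethers with aldehydes and of silyl ketene acetals with simple ketones.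

**Step 2**
Reactants: 3 ethyl (2R)-2-methyl-4-oxo-2-(trimethylsilyloxy)butanoate; 4 isoprene
Product: 5 ethyl (2R)-2-methyl-3-[(2S)-4-methyl-3,6-dihydro-2H-pyran-2-yl]-2-(trimethylsilyloxy)propanoate
Conditions: 4 (5 equiv), IDPi acid (3 mol %, antipode for Si-face attack), methylcyclohexane–CH2Cl2, −20 °C
Reagents that add atoms: none
Why: Brønsted-acid-catalysed hetero-Diels–Alder of an unactivated diene with an aliphatic aldehyde: the CH2 next to the methyl-bearing carbon of isoprene attacks the ion-paired aldehyde, so only the 2,4-disubstituted pyran forms, and the catalyst sets the new centre (2S) while the ring locks the later olefin as Z.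

**Step 3**
Reactants: 5 ethyl (2R)-2-methyl-3-[(2S)-4-methyl-3,6-dihydro-2H-pyran-2-yl]-2-(trimethylsilyloxy)propanoate
Product: 8 (3R,5S)-5-[(2Z)-4-bromo-2-methylbut-2-en-1-yl]-3-hydroxy-3-methyloxolan-2-one, via borinate bromo ester 6 (not isolated), via bromo dihydroxy ester 7 (not isolated)
Conditions: Me2BBr (1.5 equiv), CH2Cl2, −78 °C; 1 M HCl, THF, 0 °C; then TsOH (cat.), CH2Cl2, rt
Reagents that add atoms: dimethylboron bromide, CB(C)Br
Why: Boron-assisted ether cleavage by SN2 attack of bromide at the primary allylic carbon (no allyl cation, so Z is kept and the C–O bond at the stereocentre is untouched), then acid hydrolysis of the borinate and silyl ether and γ-lactonisation of the freed secondary hydroxyl onto the ester.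

**Step 4**
Reactants: 8 (3R,5S)-5-[(2Z)-4-bromo-2-methylbut-2-en-1-yl]-3-hydroxy-3-methyloxolan-2-one; 9 umbelliferone (7-hydroxy-2H-chromen-2-one)
Product: 10 7-{[(2Z)-4-[(2S,4R)-4-hydroxy-4-methyl-5-oxooxolan-2-yl]-3-methylbut-2-en-1-yl]oxy}-2H-chromen-2-one
Conditions: K2CO3 (1.5 equiv), acetone, rt, dark
Reagents that add atoms: none
Why: Williamson ether synthesis, SN2 of the phenoxide at the primary allylic bromide, which touches no stereocentre and keeps the Z geometry; the tertiary alcohol and both lactones tolerate K2CO3 in dry acetone.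

**Step 5**
Reactants: 10 7-{[(2Z)-4-[(2S,4R)-4-hydroxy-4-methyl-5-oxooxolan-2-yl]-3-methylbut-2-en-1-yl]oxy}-2H-chromen-2-one
Product: 11 7-{[(2S,3R)-3-{[(2R,4R)-4-hydroxy-4-methyl-5-oxooxolan-2-yl]methyl}-3-methyloxiran-2-yl]methoxy}-2H-chromen-2-one
Conditions: ent-Shi ketone (L-fructose-derived, 0.5 equiv), Oxone (2KHSO5·KHSO4·K2SO4), K2CO3 metered to pH 8–9, Bu4NHSO4, MeCN–CH2(OMe)2–aqueous Na2EDTA, 0 °C
Reagents that add atoms: potassium peroxymonosulfate, [K+].[O-]S(=O)(=O)OO
Why: Shi epoxidation: the chiral dioxirane transfers oxygen through a spiro transition state placed by the single vinylic H, and applying the facial rule known for the D-fructose ketone (trans-stilbene and 1-phenylcyclohexene give R,R) the L-series ketone gives the (2S,3R)-oxirane; the electron-poor coumarin olefin is not attacked and the mild pH spares both lactones.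

**Compound list**
1 | ethyl pyruvate (ethyl 2-oxopropanoate) | CCOC(=O)C(C)=O | starting material
2 | trimethyl(vinyloxy)silane | C=CO[Si](C)(C)C | starting material
3 | ethyl (2R)-2-methyl-4-oxo-2-(trimethylsilyloxy)butanoate | CCOC(=O)[C@](C)(O[Si](C)(C)C)CC=O | intermediate
4 | isoprene (2-methylbuta-1,3-diene) | C=CC(C)=C | starting material
5 | ethyl (2R)-2-methyl-3-[(2S)-4-methyl-3,6-dihydro-2H-pyran-2-yl]-2-(trimethylsilyloxy)propanoate | CCOC(=O)[C@](C)(O[Si](C)(C)C)C[C@@H]1CC(C)=CCO1 | intermediate
6 | ethyl (2R,4S,6Z)-8-bromo-4-[(dimethylboranyl)oxy]-2,6-dimethyl-2-(trimethylsilyloxy)oct-6-enoate | CCOC(=O)[C@](C)(O[Si](C)(C)C)C[C@@H](OB(C)C)C/C(C)=C\CBr | intermediate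
7 | ethyl (2R,4S,6Z)-8-bromo-2,4-dihydroxy-2,6-dimethyloct-6-enoate | CCOC(=O)[C@](C)(O)C[C@@H](O)C/C(C)=C\CBr | intermediate
8 | (3R,5S)-5-[(2Z)-4-bromo-2-methylbut-2-en-1-yl]-3-hydroxy-3-methyloxolan-2-one | C/C(C[C@H]1C[C@@](C)(O)C(=O)O1)=C/CBr | intermediate
9 | umbelliferone (7-hydroxy-2H-chromen-2-one) | Oc1ccc2ccc(=O)oc2c1 | starting material
10 | 7-{[(2Z)-4-[(2S,4R)-4-hydroxy-4-methyl-5-oxooxolan-2-yl]-3-methylbut-2-en-1-yl]oxy}-2H-chromen-2-one | C/C(C[C@H]1C[C@@](C)(O)C(=O)O1)=C/COc1ccc2ccc(=O)oc2c1 | intermediate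
11 | 7-{[(2S,3R)-3-{[(2R,4R)-4-hydroxy-4-methyl-5-oxooxolan-2-yl]methyl}-3-methyloxiran-2-yl]methoxy}-2H-chromen-2-one | C[C@]1(C[C@H]2C[C@@](C)(O)C(=O)O2)O[C@H]1COc1ccc2ccc(=O)oc2c1 | target

**Totals**
Total step count: 5. Longest linear sequence: 5 steps (1 → 3 → 5 → 8 → 10 → 11).

**Three steps most likely to fail**

Step 1 (the proposed new aldol). Pyruvate may be too weak an acceptor for the enol silane, the sense or level of induction may be poor, or the product may aldolise again. The fallback uses known chemistry and sets out from 1. A Mukaiyama aldol of 1 with 1-(ethylsulfanyl)-1-(trimethylsilyloxy)ethene, catalysed by Cu(OTf)2 and the (R,R)-tert-butyl-bis(oxazoline) ligand (THF, −78 °C, non-acidic work-up), gives ethyl (2R)-4-(ethylsulfanyl)-2-methyl-4-oxo-2-(trimethylsilyloxy)butanoate F1. Fukuyama reduction of the thioester (Et3SiH, Pd/C, acetone, rt) then gives aldehyde 3, where the route is rejoined.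

Step 2 (hetero-Diels–Alder). The β-quaternary silyloxy aldehyde may be too large for the confined acid, or the existing centre may be mismatched with the catalyst. The fallback sets out from 3. Chiral phosphoric acid (TRIP antipode for Si-face transfer) catalysed methallylboration with 2-methylallylboronic acid pinacol ester (toluene, −30 °C) gives ethyl (2R,4S)-4-hydroxy-2,6-dimethyl-2-(trimethylsilyloxy)hept-6-enoate F2. O-Allylation under non-basic conditions (allyl 2,2,2-trichloroacetimidate, TfOH cat., cyclohexane–CH2Cl2) gives ethyl (2R,4S)-2,6-dimethyl-4-(prop-2-en-1-yloxy)-2-(trimethylsilyloxy)hept-6-enoate F3. Ring-closing metathesis (second-generation Grubbs catalyst, CH2Cl2, 40 °C) then closes the same dihydropyran 5.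

Step 5 (Shi epoxidation). The facial selectivity is untested for this (Z)-trisubstituted allyl aryl ether, and the two lactones are base-sensitive. The fallback sets out from 8 and moves the epoxidation ahead of the etherification. HCO2Na in DMF displaces the bromide to give (2Z)-4-[(2S,4R)-4-hydroxy-4-methyl-5-oxooxolan-2-yl]-3-methylbut-2-en-1-yl formate F4. Brief methanolysis (NaHCO3, MeOH, rt) gives the allylic alcohol (3R,5S)-3-hydroxy-5-[(2Z)-4-hydroxy-2-methylbut-2-en-1-yl]-3-methyloxolan-2-one F5. Sharpless epoxidation (Ti(OiPr)4, L-(+)-diethyl tartrate, tBuOOH, 4 Å sieves, CH2Cl2, −20 °C) gives (3R,5R)-3-hydroxy-5-{[(2R,3S)-3-(hydroxymethyl)-2-methyloxiran-2-yl]methyl}-3-methyloxolan-2-one F6. Mitsunobu etherification with umbelliferone 9 (PPh3, DIAD, THF, 0 °C) then gives the target 11.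

**Further compounds**
F1 | step 1 | ethyl (2R)-4-(ethylsulfanyl)-2-methyl-4-oxo-2-(trimethylsilyloxy)butanoate | CCOC(=O)[C@](C)(O[Si](C)(C)C)CC(=O)SCC
F2 | step 2 | ethyl (2R,4S)-4-hydroxy-2,6-dimethyl-2-(trimethylsilyloxy)hept-6-enoate | CCOC(=O)[C@](C)(O[Si](C)(C)C)C[C@@H](O)CC(C)=C
F3 | step 2 | ethyl (2R,4S)-2,6-dimethyl-4-(prop-2-en-1-yloxy)-2-(trimethylsilyloxy)hept-6-enoate | CCOC(=O)[C@](C)(O[Si](C)(C)C)C[C@@H](OCC=C)CC(C)=C
F4 | step 5 | (2Z)-4-[(2S,4R)-4-hydroxy-4-methyl-5-oxooxolan-2-yl]-3-methylbut-2-en-1-yl formate | C/C(C[C@H]1C[C@@](C)(O)C(=O)O1)=C/COC=O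
F5 | step 5 | (3R,5S)-3-hydroxy-5-[(2Z)-4-hydroxy-2-methylbut-2-en-1-yl]-3-methyloxolan-2-one | C/C(C[C@H]1C[C@@](C)(O)C(=O)O1)=C/CO
F6 | step 5 | (3R,5R)-3-hydroxy-5-{[(2R,3S)-3-(hydroxymethyl)-2-methyloxiran-2-yl]methyl}-3-methyloxolan-2-one | C[C@]1(C[C@H]2C[C@@](C)(O)C(=O)O2)O[C@H]1CO
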